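**The neighbour.** The ochre run, where starting material took up two coupling partners to give double product, read 86.5 % on average from 30.0 min on. I reckoned Sunday's and Wednesday's flasks from the share missing from complete conversion, smaller than the share made.

| setting | blue | ochre | Friday's | Sunday's | Wednesday's |
|---|---|---|---|---|---|
| starting material | 0.95 M | 0.95 M | 0.95 M | 0.95 M | 0.95 M |
| coupling partner | 0.26 M | 1.9 M | 0.475 M | 2.38 M | 2.85 M |
| remark | run made earlier | run made earlier |  |  |  |
| time |  |  | 80 min | 80 min | 80 min |

| run | time / min | double product / % | first product / % | starting material / % |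
|---|---|---|---|---|
| blue | 6.00 | 3 | 11 | 64 |
| blue | 10.0 | 2 | 11 | 60 |
| blue | 15.0 | 5 | 12 | 56 |
| blue | 25.0 | 5 | 10 | 52 |
| blue | 30.0 | 2 | 12 | 49 |
| blue | 50.0 | 5 | 12 | 48 |
| blue | 80.0 | 4 | 12 | 48 |
| ochre | 4.00 | 66 | 9 | 2 |
| ochre | 12.0 | 79 | 2 | 1 |
| ochre | 25.0 | 84 | 2 | 3 |
| ochre | 30.0 | 86 | 2 | 1 |
| ochre | 50.0 | 88 | 2 | 0 |
| ochre | 60.0 | 85 | 1 | 1 |
| ochre | 80.0 | 87 | 0 | 2 |

(readings scatter by 1.5 percentage points)

- the analysis behind the earlier runs scatters by 1.5 percentage points, standard deviation

* final double product, as a percentage of the starting material charged, for each flask in turn (Friday's, Sunday's, Wednesday's)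

**The leak.** The ochre shortfall was 13.5 %. I supposed that this material was lost in a competition with capture by the partner, so that the shortfall would fall as c(coupling partner) rose. Shortfall times partner charge then came to 0.257 M, and this product, the leak, was what I carried to Sunday's and Wednesday's flasks.

**What mattered.** I set the length of the run aside, since the ochre run read 86 % at 30.0 min and 87 % at 80.0 min. The scatter of the plateau mean, 0.75 percentage points, moved Sunday's figure by 0.6 points. Dropping my supposition moved it further, by 2.7 points, so the supposition counted for more than the scatter.

**My numbers.** The leak gave 89.2 % for Sunday's flask and 91.0 % for Wednesday's. Friday's flask held 0.500 partner per starting material, less than the two a double product takes, which makes the partner its limiting reagent, and I set no number for it.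

**The forecast.** The forecast gave 10 % for Friday's flask and, holding that “the extra partner should convert most of the remaining reservoir”, 94 % for Sunday's, above my figure, and 95 % for Wednesday's.

**The result.** Friday's, Sunday's and Wednesday's flasks ended at 8.88 %, 91.7 % and 93.6 % double product.

    starting material + coupling partner → first product + by-product (k = 0.00749 M⁻¹ s⁻¹)
    starting material + coupling partner → other mono adduct + by-product (k = 0.00732 M⁻¹ s⁻¹)
    coupling partner + first product → double product + by-product (k = 0.0137 M⁻¹ s⁻¹)
    coupling partner + other mono adduct → double product + by-product (k = 0.0119 M⁻¹ s⁻¹)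
    starting material → decomposition product (k = 7.13 × 10⁻⁷ s⁻¹)
    2 coupling partner → self-condensation product (k = 5.82 × 10⁻⁴ M⁻¹ s⁻¹)
    starting material + by-product → side product (k = 0.00242 M⁻¹ s⁻¹)

Sunday's shortfall of 8.30 % stood as side product, 8.30 %, and its leak came to 0.198 M, less than the 0.257 M worked out from the ochre readings. Carried to Wednesday's charge, Sunday's leak gave 93.1 %, and Wednesday's flask stood at 93.6 %.

(Readings and results are simulated for an exercise; scatter was added.)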